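**Retrosynthetic overview**

- The strategy rests on the six-membered carbocycle, numbered C1 (CH carrying the dienone chain), C2 (CH–O-tigloyl), C3 (C=O), C4 (methyl-bearing oxirane carbon), C5 (oxirane CH), C6 (CH2). C1 and C2 are trans, C1 is para to C4, and the C4–C5 oxirane is a masked cyclohexene. This is the substitution pattern of a [4+2] adduct of a 2-methyl-1-silyloxybutadiene with an E-enone.
- Late disconnections: C3 ketone from C3–OTBS; the side-chain C–C(=O)–C bonds from a carbonylative Stille coupling of a C1 1-bromoethenyl group with CO and (E)-Bu3SnCH=CHC(CH3)2OH; tiglate from acetate.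
- C2–OAc from a C2 acetyl group by Baeyer–Villiger oxidation (retention); oxirane from C4=C5, delivered anti to the C3 silyl ether.
- Cyclohexene from a catalytic enantioselective Diels–Alder reaction of silyloxydiene 2 with (E)-5-bromohexa-3,5-dien-2-one 7.
- Ring order: carbocycle first (step 4), oxirane second (step 5).

Key step: step 4

Assumption: the enone is taken to bind the cationic oxazaborolidine as acrylates do (boron syn to the C=C bond, α-C–H···O contact), and the route is written for the catalyst enantiomer that sends the diene to the Re face of the acetyl-bearing carbon.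

Ring locants C1–C6 and the CIP descriptors quoted for compounds 8–18 refer to the numbering of the overview.

**Route**

Step 1
Reactants: 1 (E)-2-methylbut-2-enal
Product: 2 (E)-tert-butyldimethyl[(2-methylbuta-1,3-dien-1-yl)oxy]silane
Conditions: TBSOTf, Et3N, Et2O, 0 °C → rt
Reagents that add atoms: tert-butyldimethylsilyl trifluoromethanesulfonate, CC(C)(C)[Si](C)(C)OS(=O)(=O)C(F)(F)F
Why: Soft enolisation with O-silylation (silyl dienol ether formation), in which TBSOTf activates the aldehyde and Et3N removes a γ-proton of the s-trans enal, should give the 1-silyloxydiene mainly as the (1E) isomer, the only one that can reach the s-cis geometry needed in step 4.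

Step 2
Reactants: 3 acrolein
Product: 5 2-bromoprop-2-enal, via 2,3-dibromopropanal 4 (not isolated)
Conditions: Br2, CH2Cl2, −78 → 0 °C; then Et3N, 0 °C → rt
Reagents that add atoms: bromine, BrBr
Why: Bromine addition to the alkene followed by E1cB dehydrobromination (the acidic α-hydrogen is removed and the β-bromide leaves) is the standard entry to 2-bromoacrolein, which is used at once because it polymerises on storage.

Step 3
Reactants: 5 2-bromoprop-2-enal; 6 1-(triphenylphosphoranylidene)propan-2-one
Product: 7 (E)-5-bromohexa-3,5-dien-2-one
Conditions: CH2Cl2, 0 °C → rt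
Reagents that add atoms: none
Why: Wittig olefination with a ketone-stabilised ylide reacts only at the aldehyde and should give the (E)-enone, as such ylides do.

Step 4
Reactants: 2 (E)-tert-butyldimethyl[(2-methylbuta-1,3-dien-1-yl)oxy]silane; 7 (E)-5-bromohexa-3,5-dien-2-one
Product: 8 endo cycloadduct with C1 1-bromoethenyl, C2 acetyl, C3 OTBS, C4 methyl and a C4=C5 alkene (C1 R, C2 S, C3 S; acetyl cis to OTBS, trans to bromoethenyl)
Conditions: 3,3-diphenyl-1-(2-methylphenyl)tetrahydro-1H,3H-pyrrolo[1,2-c][1,3,2]oxazaborole (20 mol %, enantiomer chosen for the 1R,2S,3S adduct), HN(SO2CF3)2 (18 mol %), CH2Cl2, −78 → −40 °C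
Reagents that add atoms: none
Why: The N-protonated oxazaborolidine binds the acetyl oxygen and lowers the enone LUMO, and the diene then adds in a concerted, asynchronous, suprafacial [4+2] cycloaddition whose leading bond joins the unsubstituted diene terminus to the enone β-carbon. The closest known reaction type is the cationic oxazaborolidine-catalysed enantioselective Diels–Alder reaction of enones and acrylates with 1-silyloxy and alkyl dienes. The cyclohexene, the only ring made here, is closed by this intermolecular cycloaddition, which forms C1–C6 and C2–C3 together. C1 and C2 come out trans because the E geometry of the enone is carried through suprafacially, C3 comes out cis to the C2 acetyl group because the complexed carbonyl sits endo to the (E)-silyloxydiene, and the absolute configuration follows from the catalyst phenyl group that covers one face of the bound enone so that the diene reaches the Re face of the acetyl-bearing carbon. The step needs regio-, endo-, facial and site selectivity: the silyloxy donor outweighs the 2-methyl group and places C3 next to the acetyl-bearing carbon (bromoethenyl para to methyl), and the α,β-alkene reacts in preference to the bromoalkene because it is the one polarised directly by the complexed carbonyl, whereas addition across the distal alkene would build a quaternary C–Br centre without endo carbonyl overlap. Low temperature and the robust TBS ether should hold back Mukaiyama–Michael addition and loss of the silyl group, and the β-silyloxy ketone is taken on without exposure to base.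

Step 5
Reactants: 8 endo cycloadduct
Product: 10 epoxy acetate (1R,2S,3S,4S,5S) with C2 OAc and a C4–C5 oxirane cis to the C1 bromoethenyl group, via epoxy ketone 9 (not isolated)
Conditions: mCPBA (4 equiv), Na2HPO4, CH2Cl2, 0 °C → rt
Reagents that add atoms: 3-chloroperoxybenzoic acid, OOC(=O)c1cccc(Cl)c1
Why: Prilezhaev epoxidation of the electron-rich trisubstituted C4=C5 alkene is fast and should occur anti to the pseudoaxial allylic C3 silyl ether (setting C4 and C5 on the face of the C1 substituent), after which the slower Baeyer–Villiger oxidation of the methyl ketone proceeds with migration of the secondary ring carbon and retention at C2, while the electron-poor bromoalkene is left alone.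

Step 6
Reactants: 10 epoxy acetate
Product: 11 epoxy alcohol (1R,2S,3S,4S,5S) with free C2 OH
Conditions: i-Bu2AlH, CH2Cl2, −78 °C; aq. potassium sodium tartrate
Reagents that add atoms: none
Why: Reductive ester cleavage by i-Bu2AlH at low temperature removes the acetate (the only carbonyl group present) through an aluminium alkoxide that should not trigger 1,2-silyl migration to the cis-vicinal oxygen or a Payne-type opening, and neither the oxirane nor the alkenyl bromide reacts at −78 °C.

Step 7
Reactants: 11 epoxy alcohol; 12 (E)-2-methylbut-2-enoyl chloride
Product: 13 bromoethenyl tiglate (1R,2S,3S,4S,5S)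
Conditions: pyridine, DMAP (cat.), CH2Cl2, 0 → 40 °C
Reagents that add atoms: none
Why: DMAP-catalysed acylation (nucleophilic catalysis through the acylpyridinium ion) esterifies the hindered secondary alcohol with retention at C2, and pyridine in place of a stronger amine avoids vinylketene formation and deconjugation of the tigloyl group.

Step 8
Reactants: 14 2-methylbut-3-yn-2-ol
Product: 15 (E)-2-methyl-4-(tributylstannyl)but-3-en-2-ol
Conditions: Bu3SnH, PdCl2(PPh3)2 (2 mol %), THF, 0 °C → rt
Reagents that add atoms: tributyltin hydride, CCCC[SnH](CCCC)CCCC
Why: Palladium-catalysed hydrostannation adds Sn–H syn across the terminal alkyne with tin at the carbon remote from the bulky tertiary carbinol, which should give the (E)-vinylstannane (any internal regioisomer is removed by chromatography).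

Step 9
Reactants: 13 bromoethenyl tiglate; 15 (E)-2-methyl-4-(tributylstannyl)but-3-en-2-ol
Product: 16 silyl-protected dienone (1S,2S,3S,4S,5S)
Conditions: Pd(PPh3)4 (10 mol %), CO (3 atm), toluene, 80 °C
Reagents that add atoms: carbon monoxide, [C-]#[O+]
Why: Carbonylative Stille coupling (oxidative addition of the alkenyl bromide to zerovalent palladium, CO insertion to the acylpalladium species, transmetalation of the vinylstannane with retention of its E geometry, reductive elimination) builds the cross-conjugated dienone, and the substrate offers no allylic leaving group for π-allyl chemistry because the tiglate is homoallylic and the oxirane isolated.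

Step 10
Reactants: 16 silyl-protected dienone
Product: 17 C3 alcohol (1S,2S,3S,4R,5S; same geometry as 16, the C4 descriptor changes with the priorities)
Conditions: HF·pyridine, pyridine, THF, 0 °C → rt
Reagents that add atoms: none
Why: Fluoride-mediated desilylation under buffered, non-basic conditions removes the TBS group without the acyl migration between the cis C2 and C3 oxygens, the Payne rearrangement or the conjugate addition that basic fluoride would invite, and buffered HF·pyridine is tolerated by trisubstituted oxiranes.

Step 11
Reactants: 17 C3 alcohol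
Product: 18 CNP0263368.1 (1S,2S,4S,5S)
Conditions: Dess–Martin periodinane, NaHCO3, CH2Cl2, 0 °C → rt
Reagents that add atoms: none
Why: Dess–Martin oxidation converts the hindered secondary C3 alcohol into the ketone under neutral buffered conditions, the tertiary allylic alcohol cannot be oxidised, and no stereocentre (C2 included) is exposed to base.

**Compound list**

1 | (E)-2-methylbut-2-enal (tiglaldehyde) | C/C=C(\C)C=O | starting material
2 | (E)-tert-butyldimethyl[(2-methylbuta-1,3-dien-1-yl)oxy]silane | C=C/C(C)=C/O[Si](C)(C)C(C)(C)C | intermediate
3 | acrolein (prop-2-enal) | C=CC=O | starting material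
4 | 2,3-dibromopropanal (racemic, not isolated) | O=CC(Br)CBr | intermediate
5 | 2-bromoprop-2-enal (2-bromoacrolein) | C=C(Br)C=O | intermediate
6 | 1-(triphenylphosphoranylidene)propan-2-one | CC(=O)C=P(c1ccccc1)(c1ccccc1)c1ccccc1 | starting material
7 | (E)-5-bromohexa-3,5-dien-2-one | CC(=O)/C=C/C(Br)=C | intermediate
8 | 1-[(1S,2S,6R)-6-(1-bromoethenyl)-2-[(tert-butyldimethylsilyl)oxy]-3-methylcyclohex-3-en-1-yl]ethan-1-one (IUPAC locants; overview numbering C1 R, C2 S, C3 S) | C=C(Br)[C@@H]1CC=C(C)[C@@H](O[Si](C)(C)C(C)(C)C)[C@H]1C(C)=O | intermediate
9 | epoxy ketone: 8 with a C4–C5 oxirane cis to the C1 bromoethenyl group and anti to OTBS, (1R,2S,3S,4S,5S), not isolated | C=C(Br)[C@@H]1C[C@@H]2O[C@]2(C)[C@@H](O[Si](C)(C)C(C)(C)C)[C@H]1C(C)=O | intermediate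
10 | epoxy acetate: C2 acetate of the (1R,2S,3S,4S,5S)-1-(1-bromoethenyl)-3-[(tert-butyldimethylsilyl)oxy]-4-methyl-4,5-epoxycyclohexan-2-ol | C=C(Br)[C@@H]1C[C@@H]2O[C@]2(C)[C@@H](O[Si](C)(C)C(C)(C)C)[C@H]1OC(C)=O | intermediate
11 | epoxy alcohol: (1R,2S,3S,4S,5S)-1-(1-bromoethenyl)-3-[(tert-butyldimethylsilyl)oxy]-4-methyl-4,5-epoxycyclohexan-2-ol | C=C(Br)[C@@H]1C[C@@H]2O[C@]2(C)[C@@H](O[Si](C)(C)C(C)(C)C)[C@H]1O | intermediate
12 | (E)-2-methylbut-2-enoyl chloride (tigloyl chloride) | C/C=C(\C)C(Cl)=O | starting material
13 | bromoethenyl tiglate: C2 (E)-2-methylbut-2-enoate of 11, (1R,2S,3S,4S,5S) | C=C(Br)[C@@H]1C[C@@H]2O[C@]2(C)[C@@H](O[Si](C)(C)C(C)(C)C)[C@H]1OC(=O)/C(C)=C/C | intermediate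
14 | 2-methylbut-3-yn-2-ol | CC(C)(O)C#C | starting material
15 | (E)-2-methyl-4-(tributylstannyl)but-3-en-2-ol | CCCC[Sn](CCCC)(CCCC)/C=C/C(C)(C)O | intermediate
16 | silyl-protected dienone: target skeleton with C3 OTBS in place of the C3 ketone, (1S,2S,3S,4S,5S) | C=C(C(=O)/C=C/C(C)(C)O)[C@@H]1C[C@@H]2O[C@]2(C)[C@@H](O[Si](C)(C)C(C)(C)C)[C@H]1OC(=O)/C(C)=C/C | intermediate
17 | C3 alcohol: target skeleton with C3 OH (cis to the C2 tiglate, anti to the oxirane), (1S,2S,3S,4R,5S) | C=C(C(=O)/C=C/C(C)(C)O)[C@@H]1C[C@@H]2O[C@]2(C)[C@@H](O)[C@H]1OC(=O)/C(C)=C/C | intermediate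
18 | CNP0263368.1, (1S,2S,4S,5S) | C=C(C(=O)/C=C/C(C)(C)O)[C@@H]1C[C@@H]2O[C@]2(C)C(=O)[C@H]1OC(=O)/C(C)=C/C | target

**Step count**

Total steps: 11. Longest linear sequence: 9 steps (3 → 5 → 7 → 8 → 10 → 11 → 13 → 16 → 17 → 18; steps 2, 3, 4, 5, 6, 7, 9, 10, 11).

**Steps most likely to fail**

Step 4. The risks are poor enantiofacial discrimination with this doubly unsaturated ketone, competing cycloaddition or Mukaiyama–Michael addition at the distal bromoalkene, and loss of the silyl group from the diene under the strongly acidic catalyst. The fallback sets out from 5 and exchanges the enone for an enal, the dienophile class that reacts fastest and at the lowest temperature with cationic oxazaborolidines. Wittig reaction of 5 with (triphenylphosphoranylidene)acetaldehyde in CH2Cl2 should give (E)-4-bromopenta-2,4-dienal F1. Its cycloaddition with 2 at −95 to −78 °C should give the aldehyde adduct F2, which has the configuration of 8 with CHO in place of acetyl. The catalyst enantiomer is chosen afresh here to give F2, because the formyl C–H···O binding mode turns the other face of the α-carbon to the diene. Addition of MeMgBr (THF, −78 °C) should give the methyl carbinol F3 as a mixture at the carbinol carbon, and Dess–Martin oxidation comes back to the route at 8.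

Step 9. The risks are slow oxidative addition of the hindered 1,1-disubstituted alkenyl bromide under CO, direct coupling without CO uptake, and protodestannylation or homocoupling of the stannane. The fallback sets out from 13 and forms the same C–C bond by carbonyl addition. Cross-metathesis of 2-methylbut-3-en-2-ol with crotonaldehyde (second-generation Grubbs catalyst, CH2Cl2, 40 °C) should give (E)-4-hydroxy-4-methylpent-2-enal F4. Nozaki–Hiyama–Kishi coupling of 13 with this aldehyde (CrCl2, NiCl2 cat., DMSO, rt) should give the bis-allylic carbinol F5 as a mixture at the carbinol carbon. MnO2 in CH2Cl2 oxidises only the secondary bis-allylic alcohol and comes back to the route at 16.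

Step 5. The risk is a sluggish Baeyer–Villiger oxidation of the hindered methyl ketone, so that on long exposure the oxirane formed first is opened by 3-chlorobenzoic acid or the bromoalkene is attacked. The fallback sets out from 8 and inverts the order of the two oxidations. Baeyer–Villiger oxidation with bis(trimethylsilyl) peroxide and catalytic TMSOTf (CH2Cl2, −40 °C), a reagent that does not epoxidise alkenes, should give the cyclohexenyl acetate F6. A short treatment with mCPBA (1.1 equiv, NaHCO3, CH2Cl2, 0 °C) then epoxidises the trisubstituted alkene anti to the silyl ether and comes back to the route at 10.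

Further compounds
F1 | step 4 | (E)-4-bromopenta-2,4-dienal | O=C/C=C/C(Br)=C
F2 | step 4 | 6-(1-bromoethenyl)-2-[(tert-butyldimethylsilyl)oxy]-3-methylcyclohex-3-ene-1-carbaldehyde, configured as 8 | C=C(Br)[C@@H]1CC=C(C)[C@@H](O[Si](C)(C)C(C)(C)C)[C@H]1C=O
F3 | step 4 | 1-[6-(1-bromoethenyl)-2-[(tert-butyldimethylsilyl)oxy]-3-methylcyclohex-3-en-1-yl]ethan-1-ol, ring configured as 8, carbinol carbon as a mixture | C=C(Br)[C@@H]1CC=C(C)[C@@H](O[Si](C)(C)C(C)(C)C)[C@H]1C(C)O
F4 | step 9 | (E)-4-hydroxy-4-methylpent-2-enal | CC(C)(O)/C=C/C=O
F5 | step 9 | bis-allylic carbinol: 16 with CH(OH) in place of the side-chain ketone, carbinol carbon as a mixture | C=C(C(O)/C=C/C(C)(C)O)[C@@H]1C[C@@H]2O[C@]2(C)[C@@H](O[Si](C)(C)C(C)(C)C)[C@H]1OC(=O)/C(C)=C/C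
F6 | step 5 | cyclohexenyl acetate: 8 with OAc in place of the C2 acetyl group (retention) | C=C(Br)[C@@H]1CC=C(C)[C@@H](O[Si](C)(C)C(C)(C)C)[C@H]1OC(C)=O
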